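## Analysis of the target

Acerosin is a flavone, a 2-aryl-4H-chromen-4-one in which the benzo ring A and the pyranone ring C share the C4a–C8a bond and the aryl ring B sits on C2; it has no stereocentre. Ring A is hexasubstituted: C4a carries the C4 carbonyl, C5 a hydroxyl hydrogen-bonded to that carbonyl, C6 a methoxy group, C7 a hydroxyl, C8 a methoxy group and C8a the ring oxygen O1. Ring B is an isovanillyl unit (3'-OH, 4'-OMe). The sensitive features are the three phenols, the para-related 5-hydroxy/8-methoxy pair that an oxidant can take to a 5,8-quinone, the enone C2=C3–C4=O that opens in hot alkali, and three aryl methyl ethers that must survive the unmasking of the phenols. The difficulty is therefore regiochemical rather than skeletal: five differentiated oxygens must be placed on adjacent carbons of ring A and exactly three hydroxyls freed in the whole molecule. The strategy rests on the fact that the oxygens on C6, C7 and C8 form the 3,4,5-pattern of a syringoyl group, whose mirror plane through C7 and C4a makes its two ortho C–H positions identical. One of these becomes C8a, which lies ortho to the C8 methoxy group and para to the C6 methoxy group and is therefore where a radical cation of ring A carries positive charge; the other becomes C5, peri to the C4 carbonyl and open to carbonyl-directed oxygenation. In addition, opening and reclosure of ring C through the C5 oxygen (Wessely–Moser isomerisation) regenerates the same compound, so the endgame cannot scramble ring A.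

## Retrosynthetic reasoning

**12 to 11.** Only the ester C–O bond of a 3'-O-acetate is cut. The acetate is more than a protecting group: it keeps ring B harder to oxidise than ring A in the ring-forming step, so it is carried to the end and removed last by mild methanolysis, which leaves the pyranone and the methyl ethers alone.

**11 to 10.** The C7 oxygen is traced back to an isopropyl ether. The forward reaction has to cleave one secondary alkyl aryl ether next to three methyl ethers. A Lewis acid that ionises the secondary C–O bond far faster than a methyl C–O bond does this. An isopropyl ether is chosen because it survives base, anodic oxidation and hot acid better than a benzyl ether would.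

**10 to 8, through trifluoroacetate 9.** The C5–O bond is cut back to C5–H. This is the one remaining hydrogen of ring A and it lies peri to the C4 carbonyl, so a ruthenium-catalysed, carbonyl-directed C–H oxygenation can reach it and nothing else. The gain is that the ring A precursor needs three oxygens instead of four and keeps its mirror symmetry for the ring closure. The forward reaction must add oxygen without letting the oxidant attack the electron-rich ring; the new oxygen is therefore delivered as the electron-poor ester 9 and is only unmasked to 10 on work-up.

**8 to 7.** This is the strategic cut, O1–C8a, back to an arene C–H and an enol O–H. The classical flavone disconnections (O1–C2 cyclodehydration, C4–C4a acylation) need an ortho-hydroxyaryl ketone whose ring already carries four or five oxygens in fixed order. Cutting O1–C8a instead makes ring A a plain syringoyl group in 7, and either ortho carbon gives the same product. The forward reaction must remove two electrons and two protons and join the C2 oxygen to the ring carbon that is ortho to one methoxy group and para to the other. An anode does this without any reagent.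

**7 to 4 and 6.** The C3–C4 bond between the central methylene carbon and the ring A carbonyl is cut. This places the acyl electrophile on the ring A side (acid chloride 4) and the methyl ketone on the ring B side (6), both of which derive from commercial materials. The forward C-acylation must spare the aryl acetate, which rules out strong amide or alkoxide bases and points to soft enolisation.

**4 to 3 to 1, and 6 to 5.** Acid chloride 4 comes from acid 3. Acid 3 comes from syringic acid 1 by exhaustive O-isopropylation to ester 2 and saponification in the same pot. Ketone 6 is the acetate of commercial 3-hydroxy-4-methoxyacetophenone 5.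

## Alternatives that were turned down

**Alternative 1:** ring C is contracted by removing C3 as a one-carbon unit, which leads back to the 3-silyloxy-2-arylbenzofuran A2.
- Forward key step: dichlorocarbene adds across the furan C2=C3 bond of A2, and the dichlorocyclopropane opens with loss of chloride and the silyl group to give the 3-chloroflavone A1. Hydrogenolysis would then remove the chlorine and all three benzyl groups together.
- For it: ring expansion of silyl enol ethers by dihalocarbenes to 2-halo-enones is an established reaction type. All five ring A oxygens are in place before the key step, so no late C–H oxidation is needed, and the endgame is a single operation. On these two points it is stronger than the chosen route.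
- Against it: A2 already contains the hexasubstituted benzene with five differentiated oxygens, so the real problem of the target is moved into the preparation of A2 and not solved. The double bond to be cyclopropanated is fully substituted and part of an aromatic furan. The electron-rich enol ether is prone to autoxidation at C2. The basic carbene generation threatens the silyl ether. The final hydrogenolysis must remove a vinylic chloride without reducing C2=C3.
- Comparison: the chosen route builds ring A from a symmetric three-oxygen acid and adds the last two oxygens by C–H functionalisation, which is far shorter, at the price of an untested key step.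

**Alternative 2:** ring A is built onto a preformed pyranone. The precursor is the racemic 4-hydroxycyclobutenone A4, made by adding a metalated pyranone carbon to one carbonyl of the mixed squaric ester A5.
- Forward key step: heating A4 opens the four-membered ring to a vinylketene, whose ketene carbon bonds to the free pyranone carbon. Tautomerisation gives the 5,8-hydroquinone A3 (a Moore-type ring expansion). Methylation of the non-chelated C8 hydroxyl and removal of the tert-butyl and benzyl groups would follow.
- For it: every oxygen of ring A is placed by construction. The C5 and C8 hydroxyls of A3 differ because only the former is hydrogen-bonded. The key step belongs to a known reaction family. On certainty of the key step it is stronger than the chosen route.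
- Against it: the regiochemistry of C6 and C7 depends on which carbonyl of A5 is attacked, and this is controlled only by the size difference of two alkoxy groups. The hydroquinone A3 is easily oxidised to the quinone. The tert-butyl ether may lose isobutene at the thermolysis temperature. The metalated pyranone, A5, the late methylation and two deprotections add many steps.
- Comparison: the chosen route is convergent from two commercial aromatics and has no regiochemical choice in its ring-forming step.

**Alternative 3:** three bonds of ring C (O1–C8a, C4–C4a and O1–C2) are cut at once, leading to the aryne A7 and the arylpropiolic acid A8.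
- Forward key step: fluoride releases A7, the carboxylate oxygen of A8 adds to the aryne carbon remote from the benzyloxy group, the resulting aryl anion takes over the acyl carbon, and the phenoxide adds to the ynone to give the flavone A6.
- For it: it forms three bonds in one operation, is highly convergent, and insertion of arynes into the C–O bond of carboxylic acids is known. In bond-forming economy and precedent it is stronger than the chosen key step.
- Against it: A6 has hydrogen at C8. The C8 methoxy group would have to be added late at a site with no directing carbonyl, in practice by Elbs persulfate oxidation para to a freed C5 hydroxyl and selective methylation, flanked by selective debenzylations. A7 must also be released from a purpose-built trioxygenated precursor that costs several steps.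
- Comparison: both routes need one late ring A oxygenation. In the chosen route it is at C5, where the peri carbonyl fixes the site and the reaction is catalytic, and the ring A building block is a cheap symmetric acid.

Key step: step 5

Remark: compound 7 is drawn as the diketo tautomer although it should exist largely as the hydrogen-bonded enol. Magnesium, boron and alkali-metal salts or chelates that exist only until aqueous work-up are treated as forms of the isolated product and carry no number.

## Route

Step 1
Reactants: 1 syringic acid (4-hydroxy-3,5-dimethoxybenzoic acid)
Product: 3 4-isopropoxy-3,5-dimethoxybenzoic acid, via isopropyl ester 2 (not isolated)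
Conditions: 2-bromopropane (excess), K2CO3, DMF, 70 °C; then 2 M NaOH, MeOH, 65 °C; HCl to pH 2
Reagents that add atoms: 2-bromopropane, CC(C)Br; sodium hydroxide, [Na+].[OH-]
Why: Williamson alkylation of the phenoxide and the carboxylate gives ester 2, and saponification in the same pot returns the acid, its new hydroxyl oxygen coming from hydroxide while the ester alkoxy group leaves as propan-2-ol. The aryl isopropyl ether is inert to hydroxide.

Step 2
Reactants: 3 4-isopropoxy-3,5-dimethoxybenzoic acid
Product: 4 4-isopropoxy-3,5-dimethoxybenzoyl chloride
Conditions: (COCl)2, DMF (cat.), CH2Cl2, 0 °C → rt; evaporated and used crude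
Reagents that add atoms: oxalyl chloride, O=C(Cl)C(Cl)=O
Why: Acid chloride formation through the Vilsmeier-type chloroiminium intermediate is mild enough to leave the isopropyl and methyl ethers untouched. The by-products are gases.

Step 3
Reactants: 5 3-hydroxy-4-methoxyacetophenone
Product: 6 3-acetoxy-4-methoxyacetophenone (5-acetyl-2-methoxyphenyl acetate)
Conditions: Ac2O, pyridine, rt
Reagents that add atoms: acetic anhydride, CC(=O)OC(C)=O
Why: Standard O-acetylation of a phenol. The acetoxy group is chosen because it is a much weaker donor than hydroxyl or alkoxy, which keeps ring B harder to oxidise than ring A in step 5, and because it comes off under the mildest conditions at the end.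

Step 4
Reactants: 6 3-acetoxy-4-methoxyacetophenone; 4 4-isopropoxy-3,5-dimethoxybenzoyl chloride
Product: 7 1-(3-acetoxy-4-methoxyphenyl)-3-(4-isopropoxy-3,5-dimethoxyphenyl)propane-1,3-dione
Conditions: MgBr2·OEt2 (2.5 equiv), iPr2NEt (3 equiv), CH2Cl2, rt; 1 M HCl work-up
Reagents that add atoms: none
Why: Soft enolisation, a crossed Claisen-type C-acylation: magnesium coordination acidifies the methyl ketone enough for the tertiary amine to form the magnesium enolate, which is C-acylated by the acid chloride. The product is held as its magnesium diketonate, which protects it from a second acylation, and the aryl acetate meets no strong base or alkoxide.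

Step 5
Reactants: 7 1-(3-acetoxy-4-methoxyphenyl)-3-(4-isopropoxy-3,5-dimethoxyphenyl)propane-1,3-dione
Product: 8 3'-acetoxy-7-isopropoxy-6,8,4'-trimethoxyflavone
Conditions: undivided cell, graphite anode, Pt cathode, nBu4NPF6 (0.1 M), (CF3)2CHOH/CH2Cl2, constant current (5 mA cm−2, about 2.2 F mol−1), rt
Reagents that add atoms: none
Why: Proposed new method: the anode removes one electron from ring A of 7, the most electron-rich π system once ring B carries the acetoxy group, and hexafluoroisopropanol keeps the resulting radical cation alive long enough to be trapped intramolecularly; its positive charge sits on the two equivalent carbons that are ortho to one methoxy group and para to the other, and the oxygen on C2 of the Z-enol adds to one of them, the future C8a. The hydrogen-bonded chelate is not itself the reactive conformer, because in it the C2 oxygen faces the C4 carbonyl oxygen; rotation about the C3–C4 single bond to the s-trans form, which the hydrogen-bond-donating solvent eases by solvating the carbonyl, brings that oxygen over the ortho carbon of ring A. Loss of a proton, a second one-electron oxidation and loss of the C8a proton restore aromaticity and give 8, while the cathode reduces protons to dihydrogen, so no chemical oxidant is needed. The closest known reaction types are the anodic dehydrogenative lactonisation of biaryl-2-carboxylic acids, the oxidative closure of 2-hydroxybenzophenones to xanthones and the FeCl3-mediated coupling of the enol oxygen of α-aryl ketones with alkoxy-activated arenes to benzofurans; a six-membered closure of a 1,3-diketone enol onto an arene C–H has not been shown. Ring C closes by attack of oxygen on an aromatic carbon to give the six-membered ring O1–C2–C3–C4–C4a–C8a (6-endo with respect to the C4a=C8a bond), and no stereocentre is formed. The step needs oxidation of ring A in preference to ring B and to the enol, and closure onto ring A: the acetoxy group raises the potential of ring B, whose two ortho carbons are moreover meta to its only strong donor and so poorly charged, the absence of base keeps the easily oxidised diketonate out of solution, attack through C3 would need a four-membered ring, and the mirror symmetry of the syringoyl ring makes the two possible closures identical. Over-oxidation of 8 is limited by stopping near the theoretical charge and by the weak donor character of O1, which is tied up as a vinylogous ester.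

Step 6
Reactants: 8 3'-acetoxy-7-isopropoxy-6,8,4'-trimethoxyflavone
Product: 10 3'-acetoxy-5-hydroxy-7-isopropoxy-6,8,4'-trimethoxyflavone, via aryl trifluoroacetate 9 (not isolated)
Conditions: [RuCl2(p-cymene)]2 (5 mol %), PhI(OCOCF3)2 (2 equiv), CF3CO2H/(CF3CO)2O, 80 °C; then H2O work-up
Reagents that add atoms: [bis(trifluoroacetoxy)iodo]benzene, O=C(OI(OC(=O)C(F)(F)F)c1ccccc1)C(F)(F)F
Why: Carbonyl-directed C–H oxygenation, a reaction type established for the C5 position of flavones: the C4 carbonyl guides ruthenium to the peri C5–H, the only hydrogen left on ring A, and oxidation of the ruthenacycle followed by C–O reductive elimination gives trifluoroacetate 9. The oxygen stays masked as an electron-poor ester while oxidant is present, which guards the para-alkoxyphenol against quinone formation, and water releases the chelated phenol 10 on work-up.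

Step 7
Reactants: 10 3'-acetoxy-5-hydroxy-7-isopropoxy-6,8,4'-trimethoxyflavone
Product: 11 3'-acetoxy-5,7-dihydroxy-6,8,4'-trimethoxyflavone
Conditions: BCl3 (3 equiv), CH2Cl2, −78 → 0 °C; then H2O
Reagents that add atoms: none
Why: Lewis-acid ether cleavage: boron coordinates the C7 oxygen and chloride takes the secondary isopropyl group far faster than a methyl group can leave. At low temperature the three methyl ethers and the aryl acetate should remain, and the boron chelate formed at the C5 hydroxyl is hydrolysed on work-up.

Step 8
Reactants: 11 3'-acetoxy-5,7-dihydroxy-6,8,4'-trimethoxyflavone
Product: 12 acerosin (5,7,3'-trihydroxy-6,8,4'-trimethoxyflavone)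
Conditions: K2CO3, MeOH, 0 °C → rt, argon; then 1 M HCl
Reagents that add atoms: none
Why: Base-mediated transesterification of an aryl acetate with methanol. The conditions are too mild to open the pyranone, and any ring opening and reclosure through the C5 oxygen would regenerate the same substitution pattern.

## Compound list

1 | syringic acid (4-hydroxy-3,5-dimethoxybenzoic acid) | COc1cc(C(=O)O)cc(OC)c1O | starting material
2 | isopropyl 4-isopropoxy-3,5-dimethoxybenzoate (not isolated) | COc1cc(C(=O)OC(C)C)cc(OC)c1OC(C)C | intermediate
3 | 4-isopropoxy-3,5-dimethoxybenzoic acid | COc1cc(C(=O)O)cc(OC)c1OC(C)C | intermediate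
4 | 4-isopropoxy-3,5-dimethoxybenzoyl chloride | COc1cc(C(Cl)=O)cc(OC)c1OC(C)C | intermediate
5 | 3-hydroxy-4-methoxyacetophenone | CC(=O)c1ccc(OC)c(O)c1 | starting material
6 | 3-acetoxy-4-methoxyacetophenone | CC(=O)Oc1cc(C(C)=O)ccc1OC | intermediate
7 | 1-(3-acetoxy-4-methoxyphenyl)-3-(4-isopropoxy-3,5-dimethoxyphenyl)propane-1,3-dione | COc1ccc(C(=O)CC(=O)c2cc(OC)c(OC(C)C)c(OC)c2)cc1OC(C)=O | intermediate
8 | 3'-acetoxy-7-isopropoxy-6,8,4'-trimethoxyflavone | COc1ccc(-c2cc(=O)c3cc(OC)c(OC(C)C)c(OC)c3o2)cc1OC(C)=O | intermediate
9 | 3'-acetoxy-7-isopropoxy-6,8,4'-trimethoxy-5-(trifluoroacetoxy)flavone (not isolated) | COc1ccc(-c2cc(=O)c3c(OC(=O)C(F)(F)F)c(OC)c(OC(C)C)c(OC)c3o2)cc1OC(C)=O | intermediate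
10 | 3'-acetoxy-5-hydroxy-7-isopropoxy-6,8,4'-trimethoxyflavone | COc1ccc(-c2cc(=O)c3c(O)c(OC)c(OC(C)C)c(OC)c3o2)cc1OC(C)=O | intermediate
11 | 3'-acetoxy-5,7-dihydroxy-6,8,4'-trimethoxyflavone | COc1ccc(-c2cc(=O)c3c(O)c(OC)c(O)c(OC)c3o2)cc1OC(C)=O | intermediate
12 | acerosin (5,7,3'-trihydroxy-6,8,4'-trimethoxyflavone) | COc1ccc(-c2cc(=O)c3c(O)c(OC)c(O)c(OC)c3o2)cc1O | target

## Step count and least certain steps

Total: 8 steps, two of them two-stage operations in one flask. Longest linear sequence: 7 steps (1 → 3 → 4 → 7 → 8 → 10 → 11 → 12); the ring B branch from 5 is 6 steps.

**Step 5 (key step).** The most likely failures are: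
- electron loss from the enol or from traces of diketonate instead of ring A, leading to coupling through C3 or capture of solvent;
- trapping of the ring A radical cation by the medium before the non-chelated conformer can close;
- further oxidation of the product at C5, which lies para to the C8 methoxy group.

Fallback in known chemistry, setting out from 3 and returning at 8: the same O1–C8a bond would be made from a halide. Acid 3 would be brominated at one of its two equivalent activated ortho positions (NBS, MeCN, rt) to 2-bromo-4-isopropoxy-3,5-dimethoxybenzoic acid F1. This would be converted with (COCl)2 and catalytic DMF into 2-bromo-4-isopropoxy-3,5-dimethoxybenzoyl chloride F2 and joined to 6 under the soft-enolisation conditions of step 4 to give 1-(3-acetoxy-4-methoxyphenyl)-3-(2-bromo-4-isopropoxy-3,5-dimethoxyphenyl)propane-1,3-dione F3. Intramolecular Ullmann-type O-arylation of its enol (CuI, 1,10-phenanthroline, anhydrous K3PO4, toluene, 100 °C, conditions under which the acetate should stay) would close ring C and deliver 8.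

**Step 6.** The most likely failures are slow ruthenation at a C5–H that is flanked by the C6 methoxy group, oxidative degradation of the tetra-oxygenated ring by the hypervalent iodine reagent, and acidolysis of the isopropyl ether in hot trifluoroacetic acid. Partial exchange of the 3'-acetate would only anticipate step 8.

Fallback, setting out from 8 and returning at 10: the oxygen would be introduced through boron under neutral conditions. Ketone-directed ortho C–H borylation ([Ir(OMe)(cod)]2, AsPh3, B2pin2, octane, 120 °C) should give 3'-acetoxy-7-isopropoxy-6,8,4'-trimethoxy-5-(4,4,5,5-tetramethyl-1,3,2-dioxaborolan-2-yl)flavone F4. Oxidation of the C–B bond (Oxone, acetone/H2O, 0 °C) would give 10 without the arene ever meeting an oxidant in strong acid.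

**Step 4.** The most likely failure is acyl scrambling: transfer of the acetyl group from the aryl acetate to the magnesium enolate or diketonate, or a second aroylation of the product.

Fallback, setting out from 4 and 5 and returning at 7: the acetate would be put on after the carbon–carbon bond is made. Acid chloride 4 would be quenched with methanol to methyl 4-isopropoxy-3,5-dimethoxybenzoate F5. Claisen condensation with the unprotected ketone 5 (LiN(SiMe3)2, 3.2 equiv, THF, −78 °C → rt), in which the lithium phenoxide is a spectator and only the ketone enolate attacks the ester, should give 1-(3-hydroxy-4-methoxyphenyl)-3-(4-isopropoxy-3,5-dimethoxyphenyl)propane-1,3-dione F6. Acetylation with one equivalent of Ac2O (Et3N, catalytic DMAP, CH2Cl2, 0 °C) would return 7; any enol acetate formed is a vinylogous anhydride and should pass its acetyl group on to the phenol.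

**Step 7.** The most likely failure is over-dealkylation: loss of the C6 methyl ether, which lies next to the boron chelate formed at the C5 hydroxyl and the C4 carbonyl, or of the C8 methyl ether on prolonged exposure.

Fallback, setting out from 8 and returning at 11: the order of dealkylation and oxygenation would be inverted. BCl3 acting on 8, which has no C5 hydroxyl and so no peri chelate holding the Lewis acid next to the C6 methoxy group, should give 3'-acetoxy-7-hydroxy-6,8,4'-trimethoxyflavone F7. In the CF3CO2H/(CF3CO)2O medium of step 6 the free phenol would be capped in the flask as 3'-acetoxy-6,8,4'-trimethoxy-7-(trifluoroacetoxy)flavone F8. The ruthenium-catalysed oxygenation would then give 3'-acetoxy-6,8,4'-trimethoxy-5,7-bis(trifluoroacetoxy)flavone F9, and aqueous work-up would release 11 directly.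

## Further compounds

F1 | step 5 | 2-bromo-4-isopropoxy-3,5-dimethoxybenzoic acid | COc1cc(C(=O)O)c(Br)c(OC)c1OC(C)C
F2 | step 5 | 2-bromo-4-isopropoxy-3,5-dimethoxybenzoyl chloride | COc1cc(C(Cl)=O)c(Br)c(OC)c1OC(C)C
F3 | step 5 | 1-(3-acetoxy-4-methoxyphenyl)-3-(2-bromo-4-isopropoxy-3,5-dimethoxyphenyl)propane-1,3-dione | COc1ccc(C(=O)CC(=O)c2cc(OC)c(OC(C)C)c(OC)c2Br)cc1OC(C)=O
F4 | step 6 | 3'-acetoxy-7-isopropoxy-6,8,4'-trimethoxy-5-(4,4,5,5-tetramethyl-1,3,2-dioxaborolan-2-yl)flavone | COc1ccc(-c2cc(=O)c3c(B4OC(C)(C)C(C)(C)O4)c(OC)c(OC(C)C)c(OC)c3o2)cc1OC(C)=O
F5 | step 4 | methyl 4-isopropoxy-3,5-dimethoxybenzoate | COC(=O)c1cc(OC)c(OC(C)C)c(OC)c1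
F6 | step 4 | 1-(3-hydroxy-4-methoxyphenyl)-3-(4-isopropoxy-3,5-dimethoxyphenyl)propane-1,3-dione | COc1ccc(C(=O)CC(=O)c2cc(OC)c(OC(C)C)c(OC)c2)cc1O
F7 | step 7 | 3'-acetoxy-7-hydroxy-6,8,4'-trimethoxyflavone | COc1ccc(-c2cc(=O)c3cc(OC)c(O)c(OC)c3o2)cc1OC(C)=O
F8 | step 7 | 3'-acetoxy-6,8,4'-trimethoxy-7-(trifluoroacetoxy)flavone | COc1ccc(-c2cc(=O)c3cc(OC)c(OC(=O)C(F)(F)F)c(OC)c3o2)cc1OC(C)=O
F9 | step 7 | 3'-acetoxy-6,8,4'-trimethoxy-5,7-bis(trifluoroacetoxy)flavone | COc1ccc(-c2cc(=O)c3c(OC(=O)C(F)(F)F)c(OC)c(OC(=O)C(F)(F)F)c(OC)c3o2)cc1OC(C)=O
A1 | alternative 1 | 3-chloro-5,7,3'-tris(benzyloxy)-6,8,4'-trimethoxyflavone | COc1ccc(-c2oc3c(OC)c(OCc4ccccc4)c(OC)c(OCc4ccccc4)c3c(=O)c2Cl)cc1OCc1ccccc1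
A2 | alternative 1 | 4,6-bis(benzyloxy)-2-(3-benzyloxy-4-methoxyphenyl)-3-(tert-butyldimethylsilyloxy)-5,7-dimethoxybenzofuran | COc1ccc(-c2oc3c(OC)c(OCc4ccccc4)c(OC)c(OCc4ccccc4)c3c2O[Si](C)(C)C(C)(C)C)cc1OCc1ccccc1
A3 | alternative 2 | 3'-benzyloxy-7-tert-butoxy-5,8-dihydroxy-6,4'-dimethoxyflavone | COc1ccc(-c2cc(=O)c3c(O)c(OC)c(OC(C)(C)C)c(O)c3o2)cc1OCc1ccccc1
A4 | alternative 2 | racemic 2-tert-butoxy-4-hydroxy-3-methoxy-4-[6-(3-benzyloxy-4-methoxyphenyl)-4-oxo-4H-pyran-3-yl]cyclobut-2-en-1-one | COc1ccc(-c2cc(=O)c(C3(O)C(OC)=C(OC(C)(C)C)C3=O)co2)cc1OCc1ccccc1
A5 | alternative 2 | 3-tert-butoxy-4-methoxycyclobut-3-ene-1,2-dione | COC1=C(OC(C)(C)C)C(=O)C1=O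
A6 | alternative 3 | 5,7,3'-tris(benzyloxy)-6,4'-dimethoxyflavone | COc1ccc(-c2cc(=O)c3c(OCc4ccccc4)c(OC)c(OCc4ccccc4)cc3o2)cc1OCc1ccccc1
A7 | alternative 3 | 3,5-bis(benzyloxy)-4-methoxybenzyne | COC1=C(OCc2ccccc2)C#CC=C1OCc1ccccc1
A8 | alternative 3 | 3-(3-benzyloxy-4-methoxyphenyl)propiolic acid | COc1ccc(C#CC(=O)O)cc1OCc1ccccc1
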